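| flask | D | Z | remark | time |
|---|---|---|---|---|
| teal | 0.25 M | 2.5 equiv | run made earlier |  |
| ochre | 0.38 M | 2.5 equiv | run made earlier |  |
| grey | 0.50 M | 3.8 equiv | run made earlier |  |
| flask | 0.50 M | 2.50 equiv |  | 20 min |
- teal (time / min: D / %, Q / %, J / %): 1.00: 95.6, 4.8, 0.4; 2.00: 92.8, 7.4, 0; 5.00: 82.2, 10.8, 1.6; 12.0: 69.4, 9.7, 0
- ochre (time / min: D / %, Q / %, J / %): 1.00: 93.3, 5.4, 0; 2.00: 87.6, 9.4, 0; 5.00: 73.2, 13.8, 1.0; 12.0: 56.7, 12.8, 2.0
- grey (time / min: D / %, Q / %, J / %): 1.50: 81.0, 13.9, 0.4; 4.00: 59.8, 20.9, 2.7; 8.00: 40.1, 20.9, 4.3; 12.0: 30.9, 17.9, 4.7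

(standard deviation of a reading: 0.5 percentage points)
- the D standing at 20 min, as a percentage of the D charged
- the Q standing at 20 min, as a percentage of the D charged
- the J standing at 20 min, as a percentage of the D charged
- the X standing at 20 min, as a percentage of the D charged
- the numbers in the tables scatter with a standard deviation of 0.5 percentage points

**The gap.** Per molar per minute is the unit for reading these runs. Call the gap what is charged less the D, Q and J standing. In grey it grows from 16.6% at 4.00 min to 34.7% at 8.00 min. Divide that gain per minute by the mean Q standing and the mean molarity of D standing, and you read 0.867 /M/min; call this the drain constant, a second-order rate constant.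

**Turning D.** By hand, less D standing should slow the drain in step. Grey's next window, with D fallen, reads 0.857 /M/min, close to the first.

**Turning Z.** By hand, a gap made through Z should read lower with less Z. Teal, charged with a third of grey's Z, reads 1.14 /M/min, which is higher. This is a reading with the scatter in it, but it shows no fall with less Z, so you should read the gap as a product of D with Q.

**Turning time.** By hand, X grows from J. Grey's readings show J growing at 0.0191 /min per unit of Q. If J passes on at that pace, and the forecast's J of 3% stands for the whole time, your estimate for the flask is about 1.15% X at 20 min: a small correction.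

**The forecast.** It gives D 37%, Q 8.5%, J 3% and X 51.5%, since the gap “must be X, so J is a short-lived intermediate”. On X it parts from the reckoning above.

**The flask.** It gives D 35.6%, Q 8.05%, J 2.48% and X 0.0603%.

    D + Z → Q (k = 0.00125 /M/s)
    Z + J → X (k = 1.24 × 10⁻⁴ /M/s)
    Z ⇌ E (K = 11.0, k = 0.00266 /s)
    Z + Q → J (k = 5.24 × 10⁻⁴ /M/s)
    D + Q → L (k = 0.00709 /M/s)

**The drain.** The gap in the flask is nearly all L, each counted as two D, and L stands at 53.8%. In the flask at 3.28 min, Q goes to L 7.5 times as fast as to J. From 10.0 min to 20 min, this flask reads a drain constant of 0.824 /M/min. For the neighbour with 0.20 M of D, grey's constant, with mean D and the end Q, gives a gap of 23.6%, and that neighbour stands at 23.0%.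

The data were computed from invented constants; the scatter is artificial.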